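**Two twins.** At 4.00 h, the last reading of spring and also of dawn, I held the two flasks side by side. Both had 0.98 equiv of D, but spring started from 62 mM of L and dawn from 82 mM.

| flask | L | D | temperature | remark | time |
|---|---|---|---|---|---|
| spring | 62 mM | 0.98 equiv | 0 °C | run made earlier |  |
| dawn | 82 mM | 0.98 equiv | 0 °C | run made earlier |  |
| violet | 41 mM | 0.320 equiv | 0 °C |  | 20 h |
| green | 41 mM | 0.660 equiv | 0 °C |  | 20 h |
| teal | 41 mM | 3.90 equiv | 0 °C |  | 20 h |
| grey | 41 mM | 0.980 equiv | 0 °C |  | 20 h |
| red | 41 mM | 2.90 equiv | 0 °C |  | 20 h |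

| run | time / h | Q / % | L / % |
|---|---|---|---|
| spring | 0.500 | 4.6 | 90.9 |
| spring | 1.00 | 8.6 | 83.6 |
| spring | 1.50 | 11.3 | 78.2 |
| spring | 2.50 | 15.5 | 68.4 |
| spring | 3.00 | 16.4 | 64.9 |
| spring | 4.00 | 18.6 | 58.0 |
| dawn | 0.333 | 4.2 | 92.6 |
| dawn | 0.500 | 6.2 | 89.8 |
| dawn | 0.667 | 8.0 | 86.8 |
| dawn | 1.00 | 11.1 | 81.2 |
| dawn | 1.50 | 14.3 | 75.3 |
| dawn | 2.50 | 18.9 | 65.4 |
| dawn | 4.00 | 22.5 | 55.1 |

(each reading ± 0.3 percentage points)



1. the flasks by amount of Q, in percent of the L charged, highest first, at 20 h (violet / green / teal / grey / red)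
2. the amount of Q, in percent of the L charged of the flask you put first, at 20 h
3. the amount of Q, in percent of the L charged of the flask you put last, at 20 h

Dawn held more Q, 22.5 % against spring's 18.6 %, yet L lost to something other than Q stood at 22.4 % in dawn and 23.4 % in spring. So I followed one L at a fork: its way to Q quickens with c_D, and its other way shows no such gain.

**Even odds.** From the first readings, with their scatter and taking c_D at its charge, I read the two ways as even at 59.4 mM in spring and 61.2 mM in dawn. I took the mean, 60.3 mM, as the even-odds concentration, the c_D at which an L is as likely to become Q as to leave the other way. Q's share at the fork, its selectivity, is then c_D/(c_D + that concentration).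

**My reckoning.** I reckoned spring's start share at 50.2 %, and by its last reading Q was 44.3 % of the L used. Teal starts at c_D 160 mM, so I reckoned its start share at 72.6 %. Scaled by spring's slip and counting teal's L as used up, that gave me 64.1 % of Q.

**The forecast.** It ran teal > red > grey > green > violet, with 40 % for the first flask and 5 % for the last, on the ground that “the order follows D equivalents”. I agreed on the order but stood higher for teal, and I had no figure of my own for violet.

**The result.** The order was teal > red > grey > green > violet, with teal at 57.0 % and violet at 2.92 %.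

    L + D → Q (k = 0.0320 L mol⁻¹ min⁻¹, Ea = 68.0 kJ mol⁻¹)
    L + D → X, rate k2*[L] as long as [D] is above zero (k = 0.00130 min⁻¹, Ea = 81.0 kJ mol⁻¹)
    D ⇌ Z (K = 25.0, k = 0.00350 min⁻¹, Ea = 95.0 kJ mol⁻¹, ΔH = −22.0 kJ mol⁻¹)
    (constants at 0 °C)

**Teal's fork.** At 20.0 h teal held X 36.8 % and L 6.22 %, so Q made up 60.7 % of Q and X together, against the 64.1 % I had reckoned from the even-odds reading. The flask like teal but with 6.60 equiv of D starts at c_D 271 mM, for which the same reading and spring's slip give a reckoned 72.2 %. It ended with Q 75.5 % beside X 22.4 %, a share of 77.1 %.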